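**Plan**

- Retrosynthesis (flavanone numbering): ring A is cut at C8–C8a and C4a–C5, then ring C at C2–C3 and O1–C8a.
- Enabling feature: without ring A, ring C (O1, C2, C3, C4, C4a, C8a) is a 2-aryl-2,3-dihydropyran-4-one. Its only stereocentre, C2, is the former formyl carbon of 2,4,6-trimethoxybenzaldehyde, and C3, C4, C4a and C8a are the four carbons of a 1-methoxy-3-siloxybutadiene.
- Forward order: ring B is bought. Ring C closes first by an enantioselective hetero-Diels–Alder reaction. Ring A closes last by a Diels–Alder reaction with a C5–C8 vinylketene acetal that already carries the prenyl group, followed by aromatisation.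
- The two cycloadditions are linked by a p-tolylsulfinyl group on C4a, introduced through the enol silane of the first cycloadduct in the same flask. A sulfoxide is preferred to a halogen for three reasons: no electrophilic halogenation is run beside the very electron-rich ring B, it activates C4a=C8a, and it leaves by syn elimination with the cis C8a–H.
- Stereochemistry: C2 is set by the chiral Cr(III) catalyst. Every later operation is aprotic and close to neutral, so neither ionisation of the 2,4,6-trimethoxybenzylic C2–O1 bond nor opening to the chalcone should scramble it.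

Key step: step 1

Assumption: the sense of induction is carried over from benzaldehyde, for which the (S,S)-(salen)Cr(III) complex is taken to open the Si face; both ligand antipodes are commercial, so the antipode is exchanged if a test run (chiral HPLC, CD) shows the opposite sense.

Step 1
Reactants: 1 Danishefsky's diene [(E)-1-methoxy-3-(trimethylsilyloxy)buta-1,3-diene]; 2 2,4,6-trimethoxybenzaldehyde
Product: 5 (2S)-5-(p-tolylsulfinyl)-2-(2,4,6-trimethoxyphenyl)-2,3-dihydro-4H-pyran-4-one (both sulfur epimers), via enol silane cycloadduct 3 (not isolated), via methoxy sulfinyl ketone 4 (not isolated)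
Conditions: (S,S)-(salen)Cr(III)BF4 (5 mol %; salen = N,N'-bis(3,5-di-tert-butylsalicylidene)-1,2-cyclohexanediamine), 4 Å MS, TBME (concentrated), -20 to 0 °C; then p-TolS(O)Cl, CH2Cl2, -78 °C; then Et3N, -78 to 0 °C
Reagents that add atoms: p-toluenesulfinyl chloride, Cc1ccc(cc1)S(Cl)=O
Why: The cationic Cr(III) centre binds the formyl oxygen of 2 anti to the aryl group, and 1 adds in a concerted but asynchronous [4+2] cycloaddition in which C2–C3 forms ahead of O1–C8a. The closest known reaction type is the catalytic enantioselective hetero-Diels–Alder reaction of 1-alkoxy-3-siloxy dienes with aromatic aldehydes under (salen)Cr(III) complexes, which stops at the enol silane cycloadduct until an acid or another electrophile is added. Ring C closes as a six-membered ring directly in the cycloaddition (endo, hence cis-3), not by a later 6-endo oxa-Michael step. C2 is controlled by the catalyst alone: the (S,S)-diamine backbone and the tert-butyl groups of the ligand are taken to leave the Si face of the bound aldehyde open, which gives 2S, and the acetal centre C8a of 3 is erased again in the same flask. Besides facial selectivity the step needs regioselectivity, secured by the polarity of 1 (nucleophilic CH2 terminus, electrophilic formyl carbon), and chemoselectivity in the sulfinylation, secured by the enol silane C4=C4a of 3, which is far more nucleophilic than ring B, so that the known C-sulfinylation of silyl enol ethers with sulfinyl chlorides goes to C4a. Et3N then removes the doubly activated C4a–H of 4 and methoxide leaves C8a (E1cB), so no protic acid meets the 2,4,6-trimethoxybenzylic C2–O1 bond, whose ionisation would racemise C2.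

Step 2
Reactants: 6 methyl acetoacetate; 7 prenyl bromide (1-bromo-3-methylbut-2-ene)
Product: 9 methyl 7-methyl-3-oxooct-6-enoate, via acetoacetate dianion 8 (not isolated)
Conditions: NaH, THF, 0 °C; n-BuLi, 0 °C; then 7, 0 °C to rt; dilute aq. HCl quench
Reagents that add atoms: none
Why: This is the γ-alkylation of an acetoacetate dianion, in which the last-formed and more basic C4 carbanion of 8 takes the primary allylic bromide by SN2, placing the prenyl group on the carbon that becomes C8.

Step 3
Reactants: 9 methyl 7-methyl-3-oxooct-6-enoate
Product: 10 methyl (E)-3-methoxy-7-methylocta-2,6-dienoate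
Conditions: HC(OMe)3, p-TsOH (cat.), MeOH, rt
Reagents that add atoms: trimethyl orthoformate, COC(OC)OC
Why: Acid-catalysed enol etherification of a β-keto ester with an orthoester gives the conjugated (E)-enol ether (OMe trans to the ester) as the thermodynamic product, which holds C4H2 cis to the ester carbonyl, and the catalytic acid at rt should leave the trisubstituted alkene alone.

Step 4
Reactants: 10 methyl (E)-3-methoxy-7-methylocta-2,6-dienoate
Product: 12 (1Z,3Z)-1,3-dimethoxy-7-methyl-1-(trimethylsilyloxy)octa-1,3,6-triene, via lithium dienolate 11 (not isolated)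
Conditions: LDA, THF, -78 °C; TMSCl, -78 °C to rt; pentane, filtration, bulb-to-bulb distillation
Reagents that add atoms: chlorotrimethylsilane, C[Si](C)(C)Cl
Why: Carbonyl-directed kinetic γ-deprotonation of a β-alkoxy enoate and O-silylation of the dienolate is the standard preparation of 1,3-dialkoxy-1-siloxy dienes, and the prenyl chain should turn away from the ester arm to give the (3Z) geometry, the one that can reach the s-cis conformation.

Step 5
Reactants: 5 (2S)-5-(p-tolylsulfinyl)-2-(2,4,6-trimethoxyphenyl)-2,3-dihydro-4H-pyran-4-one; 12 (1Z,3Z)-1,3-dimethoxy-7-methyl-1-(trimethylsilyloxy)octa-1,3,6-triene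
Product: 15 (2S)-5-hydroxy-7-methoxy-8-(3-methylbut-2-en-1-yl)-2-(2,4,6-trimethoxyphenyl)-2,3-dihydro-4H-chromen-4-one (target), via sulfinyl cycloadduct 13 (not isolated), via dihydroarene ketal 14 (not isolated)
Conditions: 12 (2.5 equiv), Eu(fod)3 (10 mol %), toluene, rt to 70 °C; then SiO2, moist CH2Cl2, rt
Reagents that add atoms: none
Why: Proposed new method: C4a=C8a of 5 is a vinylogous ester and too electron-rich by itself, but the C4a sulfinyl group and C4=O, held as a six-membered chelate by the mild Lewis acid, lower its LUMO and polarise C8a, so the nucleophilic prenyl-bearing terminus of 12 should bond to C8a and the ketene acetal carbon to C4a; suprafacial addition places C8a–H cis to the sulfoxide in 13, the geometry required for thermal syn elimination of p-toluenesulfenic acid, and 14 then loses methanol (C5–OMe with the doubly allylic C8–H) and its silyl group to give the chelated C5 phenol with OMe on C7 and prenyl on C8; the closest known reaction types are the Diels–Alder/aromatisation of 1,3-dialkoxy-1-siloxy dienes with 2-halo- and 2-sulfinyl-1,4-quinones and Diels–Alder reactions of chromones bearing an acceptor at C3, and C2 is not touched because the medium is aprotic and nearly neutral.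

**Compound list**

1 | Danishefsky's diene, (E)-1-methoxy-3-(trimethylsilyloxy)buta-1,3-diene | CO/C=C/C(=C)O[Si](C)(C)C | starting material
2 | 2,4,6-trimethoxybenzaldehyde | COc1cc(OC)c(C=O)c(OC)c1 | starting material
3 | (2S,6R)-6-methoxy-2-(2,4,6-trimethoxyphenyl)-4-(trimethylsilyloxy)-3,6-dihydro-2H-pyran (cis, endo cycloadduct) | CO[C@H]1C=C(O[Si](C)(C)C)C[C@@H](c2c(OC)cc(OC)cc2OC)O1 | intermediate
4 | (2S)-6-methoxy-5-(p-tolylsulfinyl)-2-(2,4,6-trimethoxyphenyl)tetrahydro-4H-pyran-4-one (mixture at C5, C6 and S) | COC1O[C@@H](CC(=O)C1S(=O)c1ccc(C)cc1)c1c(OC)cc(OC)cc1OC | intermediate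
5 | (2S)-5-(p-tolylsulfinyl)-2-(2,4,6-trimethoxyphenyl)-2,3-dihydro-4H-pyran-4-one (both sulfur epimers) | COc1cc(OC)c([C@@H]2CC(=O)C(=CO2)S(=O)c2ccc(C)cc2)c(OC)c1 | intermediate
6 | methyl acetoacetate | CC(=O)CC(=O)OC | starting material
7 | prenyl bromide, 1-bromo-3-methylbut-2-ene | CC(C)=CCBr | starting material
8 | sodium lithium dianion of methyl acetoacetate | COC([O-])=CC([O-])=C.[Na+].[Li+] | intermediate
9 | methyl 7-methyl-3-oxooct-6-enoate | COC(=O)CC(=O)CCC=C(C)C | intermediate
10 | methyl (E)-3-methoxy-7-methylocta-2,6-dienoate | COC(=O)/C=C(/OC)CCC=C(C)C | intermediate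
11 | lithium dienolate of 10 (oxido group cis to C3, prenyl chain trans to C2) | CO/C([O-])=C/C(OC)=C/CC=C(C)C.[Li+] | intermediate
12 | (1Z,3Z)-1,3-dimethoxy-7-methyl-1-(trimethylsilyloxy)octa-1,3,6-triene | CO/C(O[Si](C)(C)C)=C/C(OC)=C/CC=C(C)C | intermediate
13 | (2S)-5,7-dimethoxy-8-prenyl-4a-(p-tolylsulfinyl)-5-(trimethylsilyloxy)-2-(2,4,6-trimethoxyphenyl)-2,3,4a,5,8,8a-hexahydro-4H-chromen-4-one (H-8a cis to the sulfinyl group, other new centres mixtures) | COc1cc(OC)c([C@@H]2CC(=O)C3(S(=O)c4ccc(C)cc4)C(O2)C(CC=C(C)C)C(OC)=CC3(OC)O[Si](C)(C)C)c(OC)c1 | intermediate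
14 | (2S)-5,7-dimethoxy-8-prenyl-5-(trimethylsilyloxy)-2-(2,4,6-trimethoxyphenyl)-2,3,5,8-tetrahydro-4H-chromen-4-one | COc1cc(OC)c([C@@H]2CC(=O)C3=C(O2)C(CC=C(C)C)C(OC)=CC3(OC)O[Si](C)(C)C)c(OC)c1 | intermediate
15 | (2S)-5-hydroxy-7-methoxy-8-(3-methylbut-2-en-1-yl)-2-(2,4,6-trimethoxyphenyl)-2,3-dihydro-4H-chromen-4-one | COc1cc(OC)c([C@@H]2CC(=O)c3c(O)cc(OC)c(CC=C(C)C)c3O2)c(OC)c1 | target

**Totals**

Total step count: 5. Longest linear sequence: 4 steps (steps 2, 3, 4, 5). The other branch has 2 steps (steps 1, 5).

**Steps most likely to fail**

**Step 5 (labelled step).**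
- What may go wrong: C4a=C8a may remain too electron-rich to take up 12 before the diene is lost through silyl migration or hydrolysis. The addition may also stop after the first bond and open ring C at C8a–O1. That opening does not endanger C2, because C2–O1 stays intact.
- The fallback replaces the cycloaddition by a stepwise anionic annulation built from known reactions. It sets out from 5 and 10 and returns at 15.
- Lithium dienolate 11, made from 10 with LDA as in step 4 but not silylated, is added to 5 in THF at -78 °C. This is a Michael addition of an ester enolate to an α-sulfinyl enone, and β-alkoxy dienolates react at the γ-carbon.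
- The stabilised α-sulfinyl enolate is protonated with acetic acid to give the Michael adduct F1.
- C4a of F1 is epimerisable, so the cis arrangement of sulfoxide and C8a–H is always accessible. Warming in toluene to about 60 °C should then bring about the usual sulfoxide syn elimination to the C8a-substituted dihydropyranone F2.
- One equivalent of LiHMDS (THF, -78 to 0 °C) removes the doubly vinylogous C8–H. The extended enolate attacks the ester carbonyl (C5) through C4a in a Dieckmann-type closure, made possible by the (E)-enoate geometry that holds C8 and the ester cis. Methoxide leaves, and tautomerisation gives 15 as its phenoxide, which consumes the base before C3 can be deprotonated.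

**Step 1 (key step).**
- What may go wrong: turnover may be slow and facial selectivity incomplete with an electron-rich aldehyde substituted at both ortho positions. The enol silane may also be lost before the sulfinyl chloride arrives.
- A moderate enantiomeric purity should be upgradable by crystallisation of 15.
- If the cycloaddition itself fails, the same two bonds are made one after the other. This fallback sets out from 2 and returns at 5.
- The dilithium enolate of commercial (S)-2-hydroxy-1,2,2-triphenylethyl acetate (LDA, THF, then 2 at -78 °C or below) undergoes an auxiliary-controlled acetate aldol addition. It forms C2–C3 and is expected to give the (S)-carbinol, the crystalline aldol ester F3.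
- NaOMe in MeOH at 0 °C gives the methyl β-hydroxy ester F4.
- Excess lithiated methyl p-tolyl sulfoxide (THF, -78 to -20 °C) acylates to the hydroxy β-keto sulfoxide F5.
- DMF dimethyl acetal in toluene at rt condenses at the active methylene to the enaminone F6. The C2 hydroxyl group then displaces dimethylamine from F6, closing O1–C8a and giving 5.
- Here the sulfoxide enters as a nucleophile, so ring B never meets an electrophile.

**Step 4.**
- What may go wrong: γ-deprotonation may give the (3E) geometry, or silylation may occur on carbon. The diene then cannot reach the s-cis conformation or decomposes on distillation.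
- The fallback moves the prenyl group to the end of the synthesis. It sets out from 5 and returns at 15, and steps 2 and 3 are then not needed.
- The unsubstituted diene 1,3-dimethoxy-1-(trimethylsilyloxy)buta-1,3-diene F7 has no geometry problem at its CH2 terminus. It is made from methyl (E)-3-methoxybut-2-enoate with LDA and TMSCl.
- F7 is combined with 5 under the conditions of step 5 to give the 8-unsubstituted flavanone F8.
- Mitsunobu etherification of the C5 hydroxyl group (3-methylbut-2-en-1-ol, PPh3, DIAD, THF) gives the 5-O-prenyl ether F9.
- Eu(fod)3 (10 mol %, CHCl3, 60–80 °C) then triggers the Claisen–Cope sequence: a [3,3] shift to C6, followed by a [3,3] shift to the para position C8. This frees the C5 phenol and gives 15 under neutral conditions.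

**Further compounds**

F1 | step 5 | methyl (2E)-3-methoxy-7-methyl-4-[(6S)-4-oxo-3-(p-tolylsulfinyl)-6-(2,4,6-trimethoxyphenyl)tetrahydro-2H-pyran-2-yl]octa-2,6-dienoate | COC(=O)/C=C(/OC)C(CC=C(C)C)C1O[C@@H](CC(=O)C1S(=O)c1ccc(C)cc1)c1c(OC)cc(OC)cc1OC
F2 | step 5 | methyl (2E)-3-methoxy-7-methyl-4-[(2S)-4-oxo-2-(2,4,6-trimethoxyphenyl)-3,4-dihydro-2H-pyran-6-yl]octa-2,6-dienoate | COC(=O)/C=C(/OC)C(CC=C(C)C)C1=CC(=O)C[C@H](O1)c1c(OC)cc(OC)cc1OC
F3 | step 1 | (1S)-2-hydroxy-1,2,2-triphenylethyl (3S)-3-hydroxy-3-(2,4,6-trimethoxyphenyl)propanoate | COc1cc(OC)c([C@@H](O)CC(=O)O[C@@H](c2ccccc2)C(O)(c2ccccc2)c2ccccc2)c(OC)c1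
F4 | step 1 | methyl (3S)-3-hydroxy-3-(2,4,6-trimethoxyphenyl)propanoate | COC(=O)C[C@H](O)c1c(OC)cc(OC)cc1OC
F5 | step 1 | (4S)-4-hydroxy-1-(p-tolylsulfinyl)-4-(2,4,6-trimethoxyphenyl)butan-2-one | COc1cc(OC)c([C@@H](O)CC(=O)CS(=O)c2ccc(C)cc2)c(OC)c1
F6 | step 1 | (5S)-1-(dimethylamino)-5-hydroxy-2-(p-tolylsulfinyl)-5-(2,4,6-trimethoxyphenyl)pent-1-en-3-one | COc1cc(OC)c([C@@H](O)CC(=O)C(=CN(C)C)S(=O)c2ccc(C)cc2)c(OC)c1
F7 | step 4 | 1,3-dimethoxy-1-(trimethylsilyloxy)buta-1,3-diene | CO/C(O[Si](C)(C)C)=C/C(=C)OC
F8 | step 4 | (2S)-5-hydroxy-7-methoxy-2-(2,4,6-trimethoxyphenyl)-2,3-dihydro-4H-chromen-4-one | COc1cc(OC)c([C@@H]2CC(=O)c3c(O)cc(OC)cc3O2)c(OC)c1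
F9 | step 4 | (2S)-7-methoxy-5-(3-methylbut-2-en-1-yloxy)-2-(2,4,6-trimethoxyphenyl)-2,3-dihydro-4H-chromen-4-one | COc1cc(OC)c([C@@H]2CC(=O)c3c(OCC=C(C)C)cc(OC)cc3O2)c(OC)c1
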